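**Retrosynthetic overview**
- The ester C–O bond is cut last: Mitsunobu coupling (with inversion) of the bicyclic dienone diol with (Z)-2-methyl-3-(methylsulfanyl)acrylic acid (fragment 3, from methyl propanoate).
- The tertiary alcohol and the second ring-B alkene come from a singlet-oxygen ene reaction on a propan-2-ylidene enone; the carbinol comes from a ketone carried as its dimethyl ketal.
- Ring B is closed by intramolecular aldol condensation after the quaternary carbon is made by alkylating a ring-A dienolate (fragment 1) with 3-(bromomethyl)-4-methylpent-3-en-2-one (fragment 2, from pent-3-yn-2-one).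
- Fragment 1 comes from phenol via p-quinone monoketal, copper-catalysed asymmetric conjugate methylation and alpha-methylation.
- Ring order: ring A is the original phenol ring; ring B is formed second.

Assumption: the (S,R,R)-phosphoramidite in step 2 is taken to give the (5R)-enone; if it gives the mirror image, the (R,S,S)-ligand is used instead.

**Ring A fragment**

Step 1
Reactants: 1 phenol
Product: 3 4,4-dimethoxycyclohexa-2,5-dien-1-one, via 4-methoxyphenol 2 (not isolated)
Conditions: PhI(OAc)2 (2.2 equiv), MeOH, 0 °C to rt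
Reagents that add atoms: methanol CO
Why: Double hypervalent-iodine oxidative dearomatisation, methanol trapping the para position twice to give the quinone monoketal; no stereocentre.

Step 2
Reactants: 3 4,4-dimethoxycyclohexa-2,5-dien-1-one
Product: 5 (5R)-4,4-dimethoxy-5-methylcyclohex-2-en-1-one, via zinc dienolate 4 (not isolated)
Conditions: Me2Zn (1.5 equiv), Cu(OTf)2 (2 mol%), (S,R,R)-binaphthol bis(1-phenylethyl)amine phosphoramidite (4 mol%), toluene, −25 °C; then sat. aq. NH4Cl
Reagents that add atoms: dimethylzinc C[Zn]C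
Why: Copper-catalysed enantioselective conjugate addition desymmetrises the prochiral dienone, the chiral copper–phosphoramidite complex choosing one enone arm and face to set the methyl-bearing centre as R.

Step 3
Reactants: 5 (5R)-4,4-dimethoxy-5-methylcyclohex-2-en-1-one
Product: 7 (5R,6R)-4,4-dimethoxy-5,6-dimethylcyclohex-2-en-1-one, via lithium dienolate 6 (not isolated)
Conditions: LiN(iPr)2 (1.05 equiv), THF, −78 °C; then MeI, −78 to −20 °C
Reagents that add atoms: iodomethane CI
Why: Kinetic enolate alkylation at the only enolisable carbon (the other flank is vinylic, the gamma carbon is the ketal), MeI entering trans to the adjacent methyl; this centre is planarised again in step 10, so its ratio does not matter.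

**Ring B fragment**

Step 4
Reactants: 8 pent-3-yn-2-one
Product: 10 3-(hydroxymethyl)-4-methylpent-3-en-2-one, via lithium allenolate 9 (not isolated)
Conditions: Me2CuLi (from MeLi 2 equiv and CuI, Et2O, −20 °C), add 8 at −78 °C; then CH2O gas (cracked paraformaldehyde), −78 to −20 °C; sat. aq. NH4Cl
Reagents that add atoms: methyllithium [Li]C (delivered as Me2CuLi); formaldehyde C=O
Why: Cuprate conjugate addition to the ynone, then aldol trapping of the allenolate at its alpha carbon by formaldehyde; the alkene carries two identical methyls, so no geometry or stereocentre arises.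

Step 5
Reactants: 10 3-(hydroxymethyl)-4-methylpent-3-en-2-one
Product: 11 3-(bromomethyl)-4-methylpent-3-en-2-one
Conditions: PBr3 (0.4 equiv), Et2O, 0 °C
Reagents that add atoms: phosphorus tribromide BrP(Br)Br
Why: SN2 bromination of the primary allylic alcohol through its phosphite ester; the conjugated tetrasubstituted alkene keeps the bromide primary.

**Acid fragment**

Step 6
Reactants: 12 methyl propanoate
Product: 14 methyl 2-methyl-3-oxopropanoate, via sodium enolate 13 (not isolated)
Conditions: NaH (1.1 equiv), HCO2Me (1.5 equiv), cat. MeOH, THF, 0 °C to rt; then cold 1 M HCl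
Reagents that add atoms: methyl formate COC=O
Why: Crossed Claisen condensation (C-formylation), driven by formation of the stabilised enolate of the beta-formyl ester.

Step 7
Reactants: 14 methyl 2-methyl-3-oxopropanoate
Product: 15 methyl (2Z)-2-methyl-3-(tosyloxy)prop-2-enoate
Conditions: TsCl, N-methylimidazole, LiOH, MeCN, 0 °C
Reagents that add atoms: p-toluenesulfonyl chloride Cc1ccc(cc1)S(Cl)(=O)=O
Why: O-Sulfonylation of the lithium-chelated enolate, in which enolate oxygen and ester carbonyl are held cis, fixes the Z enol tosylate.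

Step 8
Reactants: 15 methyl (2Z)-2-methyl-3-(tosyloxy)prop-2-enoate
Product: 16 methyl (2Z)-2-methyl-3-(methylsulfanyl)prop-2-enoate
Conditions: NaSMe (1.05 equiv), THF/MeOH, −20 to 0 °C
Reagents that add atoms: sodium methanethiolate [Na+].[S-]C
Why: Nucleophilic vinylic substitution by addition–elimination; tosylate leaves before bond rotation, so the Z geometry (sulfur cis to the ester) is retained.

Step 9
Reactants: 16 methyl (2Z)-2-methyl-3-(methylsulfanyl)prop-2-enoate
Product: 18 (2Z)-2-methyl-3-(methylsulfanyl)prop-2-enoic acid, via lithium carboxylate 17 (not isolated)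
Conditions: LiOH, THF/H2O, rt; then 1 M HCl to pH 3
Reagents that add atoms: lithium hydroxide [Li+].[OH-]
Why: Saponification; the push–pull thioacrylate is a poor Michael acceptor and survives aqueous LiOH.

**Fragment union and endgame**

Step 10
Reactants: 7 (5R,6R)-4,4-dimethoxy-5,6-dimethylcyclohex-2-en-1-one; 11 3-(bromomethyl)-4-methylpent-3-en-2-one
Product: 20 (5R,6R)-6-(2-acetyl-3-methylbut-2-en-1-yl)-4,4-dimethoxy-5,6-dimethylcyclohex-2-en-1-one, via lithium dienolate 19 (not isolated)
Conditions: LiN(iPr)2 (1.1 equiv), THF, −78 to −40 °C; DMPU, then 11, −78 to −30 °C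
Reagents that add atoms: none
Why: Enolate alkylation (SN2 on the activated primary allylic bromide) at the only enolisable site; the bromide attacks the dienolate face anti to the neighbouring pseudoaxial methyl (A1,2 strain, the two ketal oxygens flanking both faces alike), so the quaternary centre carries its methyl cis to the secondary methyl.

Step 11
Reactants: 20 (5R,6R)-6-(2-acetyl-3-methylbut-2-en-1-yl)-4,4-dimethoxy-5,6-dimethylcyclohex-2-en-1-one
Product: 21 (2R,3R)-2-(2-acetyl-3-methylbut-2-en-1-yl)-4,4-dimethoxy-2,3-dimethylcyclohexan-1-one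
Conditions: [(Ph3P)CuH]6 (0.4 equiv), H2O (2 equiv), benzene/THF, rt; sat. aq. NH4Cl
Reagents that add atoms: none
Why: Chemoselective 1,4-reduction by copper hydride: the disubstituted ring enone reacts, the tetrasubstituted side-chain enone does not; no stereocentre is formed.

Step 12
Reactants: 21 (2R,3R)-2-(2-acetyl-3-methylbut-2-en-1-yl)-4,4-dimethoxy-2,3-dimethylcyclohexan-1-one
Product: 22 (4aR,5R)-6,6-dimethoxy-4a,5-dimethyl-3-(propan-2-ylidene)-4,4a,5,6,7,8-hexahydronaphthalen-2(3H)-one
Conditions: KOH (0.5 equiv), MeOH, 50 °C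
Reagents that add atoms: none
Why: Intramolecular aldol condensation (second half of a Robinson annulation) closes ring B from the methyl ketone onto the ring A carbonyl; the conjugated propan-2-ylidene isomer is the thermodynamic one and the stereocentres are untouched.

Step 13
Reactants: 22 (4aR,5R)-6,6-dimethoxy-4a,5-dimethyl-3-(propan-2-ylidene)-4,4a,5,6,7,8-hexahydronaphthalen-2(3H)-one
Product: 24 (4aR,5R)-3-(2-hydroxypropan-2-yl)-6,6-dimethoxy-4a,5-dimethyl-5,6,7,8-tetrahydronaphthalen-2(4aH)-one, via hydroperoxide 23 (not isolated)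
Conditions: O2, tetraphenylporphyrin (1 mol%), visible light (>450 nm), CH2Cl2, 0 °C; then PPh3
Reagents that add atoms: dioxygen O=O
Why: Schenck ene reaction of singlet oxygen with the geminal regioselectivity of s-cis enones: oxygen bonds to the beta carbon and the pseudoaxial ring hydrogen on the alpha substituent is abstracted, moving the alkene into ring B, and PPh3 reduces the hydroperoxide; the carbinol carbon bears two methyls, so no stereocentre.

Step 14
Reactants: 24 (4aR,5R)-3-(2-hydroxypropan-2-yl)-6,6-dimethoxy-4a,5-dimethyl-5,6,7,8-tetrahydronaphthalen-2(4aH)-one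
Product: 25 (1R,8aR)-7-(2-hydroxypropan-2-yl)-1,8a-dimethyl-3,4-dihydronaphthalene-2,6(1H,8aH)-dione
Conditions: pyridinium p-toluenesulfonate (0.2 equiv), acetone/H2O 10:1, 40 °C
Reagents that add atoms: water O
Why: Acid-catalysed ketal hydrolysis; the tertiary alcohol has no alpha hydrogen and its cation would be cross-conjugated to the dienone, and the methyl-bearing alpha centre is already the more stable equatorial epimer.

Step 15
Reactants: 25 (1R,8aR)-7-(2-hydroxypropan-2-yl)-1,8a-dimethyl-3,4-dihydronaphthalene-2,6(1H,8aH)-dione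
Product: 26 (4aR,5R,6S)-6-hydroxy-3-(2-hydroxypropan-2-yl)-4a,5-dimethyl-5,6,7,8-tetrahydronaphthalen-2(4aH)-one
Conditions: NaBH4 (0.5 equiv), MeOH/CH2Cl2 1:1, −40 °C
Reagents that add atoms: none
Why: Chemoselective hydride reduction of the saturated ketone over the cross-conjugated dienone; axial delivery is blocked by the 1,3-syn-axial angular methyl, so hydride enters equatorially and gives the axial 6S alcohol, cis to both methyls.

Step 16
Reactants: 26 (4aR,5R,6S)-6-hydroxy-3-(2-hydroxypropan-2-yl)-4a,5-dimethyl-5,6,7,8-tetrahydronaphthalen-2(4aH)-one; 18 (2Z)-2-methyl-3-(methylsulfanyl)prop-2-enoic acid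
Product: 27 (1R,2R,8aR)-7-(2-hydroxypropan-2-yl)-1,8a-dimethyl-6-oxo-1,2,3,4,6,8a-hexahydronaphthalen-2-yl (2Z)-2-methyl-3-(methylsulfanyl)prop-2-enoate
Conditions: PPh3 (1.5 equiv), DIAD (1.5 equiv), toluene, 0 °C to rt
Reagents that add atoms: none
Why: Mitsunobu esterification: the carboxylate displaces the axial oxyphosphonium with SN2 inversion to give the equatorial ester with the required R carbinol configuration, trans to the neighbouring methyl; the tertiary alcohol is inert.

**Compound list**

1 | phenol | Oc1ccccc1 | starting material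
2 | 4-methoxyphenol | COc1ccc(O)cc1 | intermediate (not isolated)
3 | 4,4-dimethoxycyclohexa-2,5-dien-1-one | COC1(OC)C=CC(=O)C=C1 | intermediate
4 | methylzinc (3R)-4,4-dimethoxy-3-methylcyclohexa-1,5-dien-1-olate | COC1(OC)C=CC(O[Zn]C)=C[C@H]1C | intermediate (not isolated)
5 | (5R)-4,4-dimethoxy-5-methylcyclohex-2-en-1-one | COC1(OC)C=CC(=O)C[C@H]1C | intermediate
6 | lithium (3R)-4,4-dimethoxy-3-methylcyclohexa-1,5-dien-1-olate | COC1(OC)C=CC(O[Li])=C[C@H]1C | intermediate (not isolated)
7 | (5R,6R)-4,4-dimethoxy-5,6-dimethylcyclohex-2-en-1-one (methyls trans) | COC1(OC)C=CC(=O)[C@H](C)[C@H]1C | intermediate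
8 | pent-3-yn-2-one | CC#CC(C)=O | starting material
9 | lithium 4-methylpenta-2,3-dien-2-olate | CC(C)=C=C(C)O[Li] | intermediate (not isolated)
10 | 3-(hydroxymethyl)-4-methylpent-3-en-2-one | CC(=O)C(CO)=C(C)C | intermediate
11 | 3-(bromomethyl)-4-methylpent-3-en-2-one | CC(=O)C(CBr)=C(C)C | intermediate
12 | methyl propanoate | CCC(=O)OC | starting material
13 | sodium (1Z)-3-methoxy-2-methyl-3-oxoprop-1-en-1-olate | [Na+].[O-]/C=C(/C)C(=O)OC | intermediate (not isolated)
14 | methyl 2-methyl-3-oxopropanoate (racemic, enolisable) | COC(=O)C(C)C=O | intermediate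
15 | methyl (2Z)-2-methyl-3-(tosyloxy)prop-2-enoate | Cc1ccc(cc1)S(=O)(=O)O/C=C(/C)C(=O)OC | intermediate
16 | methyl (2Z)-2-methyl-3-(methylsulfanyl)prop-2-enoate | CS/C=C(/C)C(=O)OC | intermediate
17 | lithium (2Z)-2-methyl-3-(methylsulfanyl)prop-2-enoate | [Li+].CS/C=C(/C)C([O-])=O | intermediate (not isolated)
18 | (2Z)-2-methyl-3-(methylsulfanyl)prop-2-enoic acid | CS/C=C(/C)C(=O)O | intermediate
19 | lithium (3R)-4,4-dimethoxy-2,3-dimethylcyclohexa-1,5-dien-1-olate | COC1(OC)C=CC(O[Li])=C(C)[C@H]1C | intermediate (not isolated)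
20 | (5R,6R)-6-(2-acetyl-3-methylbut-2-en-1-yl)-4,4-dimethoxy-5,6-dimethylcyclohex-2-en-1-one (methyls cis) | COC1(OC)C=CC(=O)[C@](C)(CC(C(C)=O)=C(C)C)[C@H]1C | intermediate
21 | (2R,3R)-2-(2-acetyl-3-methylbut-2-en-1-yl)-4,4-dimethoxy-2,3-dimethylcyclohexan-1-one | COC1(OC)CCC(=O)[C@](C)(CC(C(C)=O)=C(C)C)[C@H]1C | intermediate
22 | (4aR,5R)-6,6-dimethoxy-4a,5-dimethyl-3-(propan-2-ylidene)-4,4a,5,6,7,8-hexahydronaphthalen-2(3H)-one | COC1(OC)CCC2=CC(=O)C(=C(C)C)C[C@]2(C)[C@H]1C | intermediate
23 | (4aR,5R)-3-(2-hydroperoxypropan-2-yl)-6,6-dimethoxy-4a,5-dimethyl-5,6,7,8-tetrahydronaphthalen-2(4aH)-one | COC1(OC)CCC2=CC(=O)C(C(C)(C)OO)=C[C@]2(C)[C@H]1C | intermediate (not isolated)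
24 | (4aR,5R)-3-(2-hydroxypropan-2-yl)-6,6-dimethoxy-4a,5-dimethyl-5,6,7,8-tetrahydronaphthalen-2(4aH)-one | COC1(OC)CCC2=CC(=O)C(C(C)(C)O)=C[C@]2(C)[C@H]1C | intermediate
25 | (1R,8aR)-7-(2-hydroxypropan-2-yl)-1,8a-dimethyl-3,4-dihydronaphthalene-2,6(1H,8aH)-dione | O=C1CCC2=CC(=O)C(C(C)(C)O)=C[C@]2(C)[C@H]1C | intermediate
26 | (4aR,5R,6S)-6-hydroxy-3-(2-hydroxypropan-2-yl)-4a,5-dimethyl-5,6,7,8-tetrahydronaphthalen-2(4aH)-one (axial OH, cis to both methyls) | O[C@H]1CCC2=CC(=O)C(C(C)(C)O)=C[C@]2(C)[C@H]1C | intermediate
27 | (1R,2R,8aR)-7-(2-hydroxypropan-2-yl)-1,8a-dimethyl-6-oxo-1,2,3,4,6,8a-hexahydronaphthalen-2-yl (2Z)-2-methyl-3-(methylsulfanyl)prop-2-enoate | CS/C=C(/C)C(=O)O[C@@H]1CCC2=CC(=O)C(C(C)(C)O)=C[C@]2(C)[C@H]1C | target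

**Totals**

Total steps: 16. Longest linear sequence: 10 (steps 1–3 and 10–16). The ring B branch is 2 steps and the acid branch 4 steps before they join.

**Steps most likely to fail, with fallbacks**

Step 10 (quaternary-centre alkylation). The dienolate is hindered, bromide 11 carries an acidic methyl ketone that could quench it, and the facial selectivity rests on one neighbouring methyl. The fallback sets out from alcohol 10 and ketone 7 and returns at 20. Alcohol 10 is acylated with methyl chloroformate and pyridine to 2-acetyl-3-methylbut-2-en-1-yl methyl carbonate F1. Dienolate 19, generated from 7 as before and transmetallated with ZnCl2, is then allylated with F1 under Pd(PPh3)4 (Tsuji–Trost allylation at the unhindered CH2 terminus). If the diastereomer ratio is the problem, Pd2(dba)3 with a chiral tert-butyl phosphinooxazoline ligand adds catalyst control. The product is 20.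

Step 13 (singlet-oxygen ene reaction). Hydrogen abstraction from a methyl group would give the tertiary alpha-hydroperoxide with an isopropenyl group instead, and the dienone product is light-sensitive. The fallback sets out from 22 and returns at 24. Dimethyldioxirane in acetone at 0 °C epoxidises the electron-richer tetrasubstituted alkene from the face opposite the angular methyl, giving the propan-2-ylidene epoxide of 22 F2. SmI2 in THF/MeOH at −78 °C cleaves the alpha C–O bond to give (3S,4aR,5R)-3-(2-hydroxypropan-2-yl)-6,6-dimethoxy-4a,5-dimethyl-4,4a,5,6,7,8-hexahydronaphthalen-2(3H)-one F3 (either C3 epimer serves). IBX in DMSO at 70 °C then dehydrogenates the alpha-prime position to give 24.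

Step 16 (Mitsunobu inversion). The axial oxyphosphonium has anti-periplanar hydrogens on both neighbours, so E2 elimination competes with substitution. The fallback sets out from 26 and returns at 27. Al(OiPr)3 in iPrOH/toluene with a trace of acetone at 80 °C equilibrates the carbinol through ketone 25 (Meerwein–Ponndorf–Verley/Oppenauer) to the more stable equatorial epimer, (4aR,5R,6R)-6-hydroxy-3-(2-hydroxypropan-2-yl)-4a,5-dimethyl-5,6,7,8-tetrahydronaphthalen-2(4aH)-one F4. Any minor equatorial alcohol from step 15 is pooled with it. Steglich acylation of F4 with acid 18 (DCC, DMAP, CH2Cl2) proceeds with retention and gives 27.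

**Further compounds**

F1 | step 10 | 2-acetyl-3-methylbut-2-en-1-yl methyl carbonate | COC(=O)OCC(C(C)=O)=C(C)C
F2 | step 13 | epoxide of 22 at the propan-2-ylidene double bond, oxirane oxygen on the face opposite the angular methyl | COC1(OC)CCC2=CC(=O)[C@]3(OC3(C)C)C[C@]2(C)[C@H]1C
F3 | step 13 | (3S,4aR,5R)-3-(2-hydroxypropan-2-yl)-6,6-dimethoxy-4a,5-dimethyl-4,4a,5,6,7,8-hexahydronaphthalen-2(3H)-one | COC1(OC)CCC2=CC(=O)[C@H](C(C)(C)O)C[C@]2(C)[C@H]1C
F4 | step 16 | (4aR,5R,6R)-6-hydroxy-3-(2-hydroxypropan-2-yl)-4a,5-dimethyl-5,6,7,8-tetrahydronaphthalen-2(4aH)-one | O[C@@H]1CCC2=CC(=O)C(C(C)(C)O)=C[C@]2(C)[C@H]1C
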